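## Retrosynthetic overview

1. Structural feature used: O1 of the pyranone ring is bonded to C8a, which is meta to the C7 oxygen and para to C6. Cutting O1–C8a therefore leaves a 4-oxygenated cinnamic acid whose parent, 4-hydroxybenzaldehyde, has two identical carbons ortho to oxygen (the future C6 and C8), so the 2-methylbut-3-en-2-yl group goes onto C6 without a C6/C8 choice.
2. Target 16 ⇐ silyl ether 15 ⇐ (E)-acid 13, by photocatalytic E→Z isomerisation and oxidative O1–C8a closure; the pyranone ring is made last.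
3. 13 ⇐ aldehyde 5 + phosphonate 11 (C3=C4 by Horner–Wadsworth–Emmons olefination); 11 ⇐ allyl diethylphosphonoacetate 10 + diepoxy triflate 9 (C3–C1' bond by alkylation).
4. 9 ⇐ nerol 6: the 2',3'-oxirane (C2', C3') by Sharpless epoxidation, then the 6',7'-oxirane (C6') by Shi epoxidation. 5 ⇐ 4-hydroxybenzaldehyde 1 by O-prenylation, aromatic Claisen rearrangement and silylation.
5. Ring order: 2',3'-oxirane, 6',7'-oxirane, then the pyranone ring; the benzene ring is bought.

Key step: step 10

Remark on the chemistry: the phosphonate is used as its commercial allyl ester so that the carboxyl group can later be freed without hydroxide or acid, and both antipodes of the fructose-derived epoxidation ketone are taken as available.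

## Route

Step 1
Reactants: 1 4-hydroxybenzaldehyde; 2 1-bromo-3-methylbut-2-ene
Product: 3 4-[(3-methylbut-2-en-1-yl)oxy]benzaldehyde
Conditions: K2CO3, acetone, reflux
Reagents that add atoms: none
Why: Williamson ether synthesis, in which the phenoxide made acidic by the para-formyl group displaces the primary allylic bromide by SN2 at oxygen.

Step 2
Reactants: 3 4-[(3-methylbut-2-en-1-yl)oxy]benzaldehyde
Product: 4 4-hydroxy-3-(2-methylbut-3-en-2-yl)benzaldehyde
Conditions: EtOH/H2O 4:1, degassed, sealed tube, 130 °C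
Reagents that add atoms: none
Why: Aromatic Claisen rearrangement, in which the [3,3]-sigmatropic shift bonds the dimethyl-substituted allyl terminus to an ortho carbon and tautomerisation restores the phenol; both ortho carbons are identical, the para carbon is blocked by the formyl group, and the aqueous alcohol allows a temperature low enough to hold back cyclisation of the phenol onto its vinyl group.

Step 3
Reactants: 4 4-hydroxy-3-(2-methylbut-3-en-2-yl)benzaldehyde
Product: 5 3-(2-methylbut-3-en-2-yl)-4-[(triisopropylsilyl)oxy]benzaldehyde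
Conditions: i-Pr3SiOTf, 2,6-lutidine, CH2Cl2, 0 °C to rt
Reagents that add atoms: triisopropylsilyl trifluoromethanesulfonate, CC(C)[Si](OS(=O)(=O)C(F)(F)F)(C(C)C)C(C)C
Why: O-silylation of a phenol, for which the silyl triflate is reactive enough to overcome the hindrance of the neighbouring quaternary carbon while the hindered base leaves the aldehyde alone.

Step 4
Reactants: 6 nerol
Product: 7 [(2S,3R)-3-methyl-3-(4-methylpent-3-en-1-yl)oxiran-2-yl]methanol
Conditions: Ti(OiPr)4 (10 mol%), L-(+)-diethyl tartrate (12 mol%), t-BuOOH (anhydrous, in isooctane), 4 Å molecular sieves, CH2Cl2, −20 °C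
Reagents that add atoms: tert-butyl hydroperoxide, CC(C)(C)OO
Why: Sharpless asymmetric epoxidation, in which the titanium tartrate complex binds the allylic alcohol and delivers oxygen to one face of the 2,3-alkene only; L-(+)-tartrate should set C2 as S, the Z geometry of nerol fixes C3 as R (cis oxirane), and the 6,7-alkene, which has no hydroxyl handle, is left untouched.

Step 5
Reactants: 7 [(2S,3R)-3-methyl-3-(4-methylpent-3-en-1-yl)oxiran-2-yl]methanol
Product: 8 [(2S,3R)-3-{2-[(2R)-3,3-dimethyloxiran-2-yl]ethyl}-3-methyloxiran-2-yl]methanol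
Conditions: 1,2:4,5-di-O-isopropylidene-β-D-erythro-2,3-hexodiulo-2,6-pyranose (D-fructose-derived Shi ketone, 30 mol%), Oxone (2KHSO5·KHSO4·K2SO4), K2CO3, Bu4NHSO4, MeCN/CH2(OMe)2, aq. Na2B4O7/Na2EDTA buffer (pH 10.5), 0 °C
Reagents that add atoms: potassium peroxymonosulfate (active part of Oxone), [K+].[O-]S(=O)(=O)OO
Why: Shi asymmetric epoxidation, in which the chiral dioxirane formed from the ketone transfers oxygen to the remaining trisubstituted alkene through a spiro transition state; the D-fructose series should set C6' as R under reagent control, far from the existing oxirane, and the buffered cold medium spares the epoxy alcohol.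

Step 6
Reactants: 8 [(2S,3R)-3-{2-[(2R)-3,3-dimethyloxiran-2-yl]ethyl}-3-methyloxiran-2-yl]methanol
Product: 9 [(2S,3R)-3-{2-[(2R)-3,3-dimethyloxiran-2-yl]ethyl}-3-methyloxiran-2-yl]methyl trifluoromethanesulfonate
Conditions: Tf2O, 2,6-lutidine, CH2Cl2, −78 °C; cold aq. NaHCO3 wash, used at once without chromatography
Reagents that add atoms: trifluoromethanesulfonic anhydride, O=S(=O)(OS(=O)(=O)C(F)(F)F)C(F)(F)F
Why: O-sulfonylation of the primary alcohol at low temperature with a hindered base, which touches no stereocentre and gives the leaving group needed for displacement next to an oxirane.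

Step 7
Reactants: 9 [(2S,3R)-3-{2-[(2R)-3,3-dimethyloxiran-2-yl]ethyl}-3-methyloxiran-2-yl]methyl trifluoromethanesulfonate; 10 prop-2-en-1-yl (diethoxyphosphoryl)acetate
Product: 11 prop-2-en-1-yl 2-(diethoxyphosphoryl)-3-[(2S,3R)-3-{2-[(2R)-3,3-dimethyloxiran-2-yl]ethyl}-3-methyloxiran-2-yl]propanoate (both epimers at C2)
Conditions: 10 (2 equiv), NaH (1.5 equiv), THF, 0 °C; then 9, −78 to −20 °C; sat. NH4Cl at −20 °C
Reagents that add atoms: none
Why: SN2 C-alkylation of a phosphonoacetate anion by a primary triflate, which at low temperature should be much faster than opening of either oxirane; the surplus of neutral 10, the stronger acid, should reprotonate any anion of 11 before it can attack C2'.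

Step 8
Reactants: 11 prop-2-en-1-yl 2-(diethoxyphosphoryl)-3-[(2S,3R)-3-{2-[(2R)-3,3-dimethyloxiran-2-yl]ethyl}-3-methyloxiran-2-yl]propanoate; 5 3-(2-methylbut-3-en-2-yl)-4-[(triisopropylsilyl)oxy]benzaldehyde
Product: 12 prop-2-en-1-yl (2E)-2-{[(2S,3R)-3-{2-[(2R)-3,3-dimethyloxiran-2-yl]ethyl}-3-methyloxiran-2-yl]methyl}-3-{3-(2-methylbut-3-en-2-yl)-4-[(triisopropylsilyl)oxy]phenyl}prop-2-enoate
Conditions: LiN(SiMe3)2 (0.95 equiv relative to 11), THF, −78 °C; then 5, −78 to 0 °C
Reagents that add atoms: none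
Why: Horner–Wadsworth–Emmons olefination, in which the carbanion is made and captured by the non-enolisable aldehyde at −78 °C before it can reach the neighbouring oxirane; both phosphonate epimers converge, the E ester should predominate, and any Z ester is carried on because step 10 equilibrates the alkene geometry.

Step 9
Reactants: 12 prop-2-en-1-yl (2E)-2-{[(2S,3R)-3-{2-[(2R)-3,3-dimethyloxiran-2-yl]ethyl}-3-methyloxiran-2-yl]methyl}-3-{3-(2-methylbut-3-en-2-yl)-4-[(triisopropylsilyl)oxy]phenyl}prop-2-enoate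
Product: 13 (2E)-2-{[(2S,3R)-3-{2-[(2R)-3,3-dimethyloxiran-2-yl]ethyl}-3-methyloxiran-2-yl]methyl}-3-{3-(2-methylbut-3-en-2-yl)-4-[(triisopropylsilyl)oxy]phenyl}prop-2-enoic acid
Conditions: Pd(PPh3)4 (5 mol%), morpholine (3 equiv), THF, 0 °C to rt; cold pH 6 phosphate buffer work-up, acid used at once
Reagents that add atoms: none
Why: Tsuji–Trost deallylation, in which zerovalent palladium ionises the allyl ester to a π-allyl complex and the carboxylate, and morpholine takes up the allyl group; the neutral medium spares the aryl silyl ether, both oxiranes and the 2-methylbut-3-en-2-yl group, and the 4,5-epoxy acid is never exposed to strong acid.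

Step 10
Reactants: 13 (2E)-2-{[(2S,3R)-3-{2-[(2R)-3,3-dimethyloxiran-2-yl]ethyl}-3-methyloxiran-2-yl]methyl}-3-{3-(2-methylbut-3-en-2-yl)-4-[(triisopropylsilyl)oxy]phenyl}prop-2-enoic acid
Product: 15 3-{[(2S,3R)-3-{2-[(2R)-3,3-dimethyloxiran-2-yl]ethyl}-3-methyloxiran-2-yl]methyl}-6-(2-methylbut-3-en-2-yl)-7-[(triisopropylsilyl)oxy]-2H-chromen-2-one, via Z acid 14 (not isolated)
Conditions: (−)-riboflavin (5 mol%), O2 (1 atm), 2,6-lutidine (1 equiv), MeCN/MeOH 1:1, 402 nm LEDs, rt
Reagents that add atoms: none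
Why: Photoexcited riboflavin first acts as a triplet sensitiser and equilibrates the trisubstituted alkene by energy transfer, so that 13 is turned into the Z acid 14, the only isomer whose carboxyl group lies over the ring; the excited flavin then takes one electron from the electron-rich silyloxyarene carboxylate, the carboxyl oxygen bonds to the ortho carbon C8a, and a second oxidation with loss of the C8a proton restores the benzene ring while O2 reoxidises the reduced flavin to give H2O2. The closest known reaction type is the flavin-photocatalysed isomerisation and oxidative lactonisation of cinnamic acids to coumarins, related to the photoredox dehydrogenative lactonisation of 2-arylbenzoic acids. The pyranone ring closes by attack of carboxylate oxygen on an arene carbon, a six-membered closure that is 6-endo with respect to the C4a–C8a bond, and this irreversible closure drains the Z isomer from the photostationary mixture. No stereocentre is formed and C2', C3' and C6' are not touched, because the medium is neutral and the lutidine buffer keeps the acid from opening the 2',3'-oxirane. The step needs closure at C8a and not at the other ortho carbon C5; the quaternary carbon of the 2-methylbut-3-en-2-yl group on C6 flanks C5 and shields it, whereas C8a has only the C8 hydrogen beside it. Oxygen-derived side reactions should be slight, since the remaining alkenes are a monosubstituted vinyl group and an electron-poor acrylate, neither a good partner for singlet oxygen, and the phenol is masked as its silyl ether.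

Step 11
Reactants: 15 3-{[(2S,3R)-3-{2-[(2R)-3,3-dimethyloxiran-2-yl]ethyl}-3-methyloxiran-2-yl]methyl}-6-(2-methylbut-3-en-2-yl)-7-[(triisopropylsilyl)oxy]-2H-chromen-2-one
Product: 16 3-{[(2S,3R)-3-{2-[(2R)-3,3-dimethyloxiran-2-yl]ethyl}-3-methyloxiran-2-yl]methyl}-7-hydroxy-6-(2-methylbut-3-en-2-yl)-2H-chromen-2-one
Conditions: Bu4NF (1.1 equiv), AcOH (1.1 equiv), THF, 0 °C
Reagents that add atoms: none
Why: Fluoride-induced cleavage of an aryl silyl ether, driven by the Si–F bond and the good phenoxide leaving group; acetic acid buffers the phenoxide so that the lactone and the oxiranes do not meet a strong base.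

## Compound list

1 | 4-hydroxybenzaldehyde | O=Cc1ccc(O)cc1 | starting material
2 | 1-bromo-3-methylbut-2-ene | CC(C)=CCBr | starting material
3 | 4-[(3-methylbut-2-en-1-yl)oxy]benzaldehyde | CC(C)=CCOc1ccc(C=O)cc1 | intermediate
4 | 4-hydroxy-3-(2-methylbut-3-en-2-yl)benzaldehyde | C=CC(C)(C)c1cc(C=O)ccc1O | intermediate
5 | 3-(2-methylbut-3-en-2-yl)-4-[(triisopropylsilyl)oxy]benzaldehyde | C=CC(C)(C)c1cc(C=O)ccc1O[Si](C(C)C)(C(C)C)C(C)C | intermediate
6 | nerol, (2Z)-3,7-dimethylocta-2,6-dien-1-ol | CC(C)=CCC/C(C)=C\CO | starting material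
7 | [(2S,3R)-3-methyl-3-(4-methylpent-3-en-1-yl)oxiran-2-yl]methanol | OC[C@@H]1O[C@]1(C)CCC=C(C)C | intermediate
8 | [(2S,3R)-3-{2-[(2R)-3,3-dimethyloxiran-2-yl]ethyl}-3-methyloxiran-2-yl]methanol | OC[C@@H]1O[C@]1(C)CC[C@H]1OC1(C)C | intermediate
9 | [(2S,3R)-3-{2-[(2R)-3,3-dimethyloxiran-2-yl]ethyl}-3-methyloxiran-2-yl]methyl trifluoromethanesulfonate | FC(F)(F)S(=O)(=O)OC[C@@H]1O[C@]1(C)CC[C@H]1OC1(C)C | intermediate
10 | prop-2-en-1-yl (diethoxyphosphoryl)acetate (allyl diethylphosphonoacetate) | C=CCOC(=O)CP(=O)(OCC)OCC | starting material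
11 | prop-2-en-1-yl 2-(diethoxyphosphoryl)-3-[(2S,3R)-3-{2-[(2R)-3,3-dimethyloxiran-2-yl]ethyl}-3-methyloxiran-2-yl]propanoate (both epimers at C2) | C=CCOC(=O)C(C[C@@H]1O[C@]1(C)CC[C@H]1OC1(C)C)P(=O)(OCC)OCC | intermediate
12 | prop-2-en-1-yl (2E)-2-{[(2S,3R)-3-{2-[(2R)-3,3-dimethyloxiran-2-yl]ethyl}-3-methyloxiran-2-yl]methyl}-3-{3-(2-methylbut-3-en-2-yl)-4-[(triisopropylsilyl)oxy]phenyl}prop-2-enoate | C=CCOC(=O)/C(C[C@@H]1O[C@]1(C)CC[C@H]1OC1(C)C)=C/c1ccc(O[Si](C(C)C)(C(C)C)C(C)C)c(C(C)(C)C=C)c1 | intermediate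
13 | (2E)-2-{[(2S,3R)-3-{2-[(2R)-3,3-dimethyloxiran-2-yl]ethyl}-3-methyloxiran-2-yl]methyl}-3-{3-(2-methylbut-3-en-2-yl)-4-[(triisopropylsilyl)oxy]phenyl}prop-2-enoic acid | OC(=O)/C(C[C@@H]1O[C@]1(C)CC[C@H]1OC1(C)C)=C/c1ccc(O[Si](C(C)C)(C(C)C)C(C)C)c(C(C)(C)C=C)c1 | intermediate
14 | (2Z)-2-{[(2S,3R)-3-{2-[(2R)-3,3-dimethyloxiran-2-yl]ethyl}-3-methyloxiran-2-yl]methyl}-3-{3-(2-methylbut-3-en-2-yl)-4-[(triisopropylsilyl)oxy]phenyl}prop-2-enoic acid | OC(=O)/C(C[C@@H]1O[C@]1(C)CC[C@H]1OC1(C)C)=C\c1ccc(O[Si](C(C)C)(C(C)C)C(C)C)c(C(C)(C)C=C)c1 | intermediate (not isolated)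
15 | 3-{[(2S,3R)-3-{2-[(2R)-3,3-dimethyloxiran-2-yl]ethyl}-3-methyloxiran-2-yl]methyl}-6-(2-methylbut-3-en-2-yl)-7-[(triisopropylsilyl)oxy]-2H-chromen-2-one | C=CC(C)(C)c1cc2cc(C[C@@H]3O[C@]3(C)CC[C@H]3OC3(C)C)c(=O)oc2cc1O[Si](C(C)C)(C(C)C)C(C)C | intermediate
16 | 3-{[(2S,3R)-3-{2-[(2R)-3,3-dimethyloxiran-2-yl]ethyl}-3-methyloxiran-2-yl]methyl}-7-hydroxy-6-(2-methylbut-3-en-2-yl)-2H-chromen-2-one | C=CC(C)(C)c1cc2cc(C[C@@H]3O[C@]3(C)CC[C@H]3OC3(C)C)c(=O)oc2cc1O | target

## Step count and risks

Total step count: 11. Longest linear sequence: 8 steps (nerol 6 to target 16, steps 4 to 11).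

Steps most likely to fail:

**Step 10 (key step).** The oxidative closure may not follow the isomerisation, leaving an E/Z mixture of acids. The oxidised silyloxyarene may lose its silyl group or be captured by methanol before the carboxylate bonds to C8a. The carboxyl group may instead open the 2',3'-oxirane to a lactone.
Fallback, setting out from aldehyde 5 and coming back at silyl ether 15, brings in O1 before the ring is closed:
- The aldehyde is masked in the flask with lithium N,N,N'-trimethylethylenediamide. The resulting α-amino alkoxide directs n-BuLi (THF, −20 °C) to the only unhindered ortho carbon, the future C8a.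
- Quenching with B(OMe)3 and aqueous work-up should give [2-formyl-4-(2-methylbut-3-en-2-yl)-5-(triisopropylsilyloxy)phenyl]boronic acid F1.
- Oxidation with Me3NO in CH2Cl2 should give 2-hydroxy-5-(2-methylbut-3-en-2-yl)-4-(triisopropylsilyloxy)benzaldehyde F2.
- Horner–Wadsworth–Emmons olefination of F2 with phosphonate 11 (LiCl, DBU, MeCN) should give the allyl (E)-2-hydroxycinnamate F3.
- Irradiation of F3 (365 nm, or riboflavin with visible light under argon) should isomerise it to the Z ester, which lactonises with loss of allyl alcohol to 15.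

**Step 7.** Proton exchange may generate the anion of 11, which can attack C2' in a 3-exo closure and open the oxirane to a cyclopropane. O-alkylation, double alkylation or decay of the triflate may also consume material.
Fallback, setting out from nerol 6 and coming back at phosphonate 11, makes the C3–C1' bond before the 2',3'-oxirane exists:
- Acetylation (Ac2O, pyridine) gives neryl acetate F4.
- Shi epoxidation with the D-fructose-derived ketone should prefer the 6,7-alkene, because the allylic acetate deactivates the 2,3-alkene, and give (2Z)-5-[(2R)-3,3-dimethyloxiran-2-yl]-3-methylpent-2-en-1-yl acetate F5.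
- K2CO3 in MeOH gives the alcohol F6, and CBr4/PPh3 in CH2Cl2 at 0 °C gives the allylic bromide F7.
- The sodium salt of 10 is alkylated by F7 to the alkenyl phosphonate F8, in which no oxirane lies within reach of the carbanion.
- The remaining Z alkene is epoxidised with the enantiomeric, L-fructose-derived ketone, which should deliver the 2'S,3'R oxirane and give 11.

**Step 8.** The phosphonate carbanion may open the adjacent oxirane (3-exo closure) faster than it adds to the electron-rich, slow aldehyde, or may revert from the adduct on warming and then do so.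
Fallback, setting out from triflate 9 and aldehyde 5 and coming back at ester 12, replaces the carbanion by a neutral stabilised ylide:
- Allyl (triphenylphosphoranylidene)acetate is C-alkylated by 9 (CH2Cl2, 0 °C) to the phosphonium triflate F9.
- Washing with aqueous Na2CO3 gives the α-substituted ylide F10.
- Wittig olefination of F10 with 5 in toluene at 80 °C should give 12.

## Further compounds

F1 | step 10 | [2-formyl-4-(2-methylbut-3-en-2-yl)-5-(triisopropylsilyloxy)phenyl]boronic acid | O=Cc1cc(C(C)(C)C=C)c(O[Si](C(C)C)(C(C)C)C(C)C)cc1B(O)O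
F2 | step 10 | 2-hydroxy-5-(2-methylbut-3-en-2-yl)-4-(triisopropylsilyloxy)benzaldehyde | O=Cc1cc(C(C)(C)C=C)c(O[Si](C(C)C)(C(C)C)C(C)C)cc1O
F3 | step 10 | prop-2-en-1-yl (2E)-2-{[(2S,3R)-3-{2-[(2R)-3,3-dimethyloxiran-2-yl]ethyl}-3-methyloxiran-2-yl]methyl}-3-[2-hydroxy-5-(2-methylbut-3-en-2-yl)-4-(triisopropylsilyloxy)phenyl]prop-2-enoate | C=CCOC(=O)/C(C[C@@H]1O[C@]1(C)CC[C@H]1OC1(C)C)=C/c1cc(C(C)(C)C=C)c(O[Si](C(C)C)(C(C)C)C(C)C)cc1O
F4 | step 7 | neryl acetate, (2Z)-3,7-dimethylocta-2,6-dien-1-yl acetate | CC(=O)OC/C=C(/C)CCC=C(C)C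
F5 | step 7 | (2Z)-5-[(2R)-3,3-dimethyloxiran-2-yl]-3-methylpent-2-en-1-yl acetate | CC(=O)OC/C=C(/C)CC[C@H]1OC1(C)C
F6 | step 7 | (2Z)-5-[(2R)-3,3-dimethyloxiran-2-yl]-3-methylpent-2-en-1-ol | OC/C=C(/C)CC[C@H]1OC1(C)C
F7 | step 7 | (2R)-2-[(3Z)-5-bromo-3-methylpent-3-en-1-yl]-3,3-dimethyloxirane | BrC/C=C(/C)CC[C@H]1OC1(C)C
F8 | step 7 | prop-2-en-1-yl (4Z)-2-(diethoxyphosphoryl)-7-[(2R)-3,3-dimethyloxiran-2-yl]-5-methylhept-4-enoate | C=CCOC(=O)C(C/C=C(/C)CC[C@H]1OC1(C)C)P(=O)(OCC)OCC
F9 | step 8 | {1-[(prop-2-en-1-yloxy)carbonyl]-2-[(2S,3R)-3-{2-[(2R)-3,3-dimethyloxiran-2-yl]ethyl}-3-methyloxiran-2-yl]ethyl}triphenylphosphonium trifluoromethanesulfonate | C=CCOC(=O)C(C[C@@H]1O[C@]1(C)CC[C@H]1OC1(C)C)[P+](c1ccccc1)(c1ccccc1)c1ccccc1.[O-]S(=O)(=O)C(F)(F)F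
F10 | step 8 | prop-2-en-1-yl 3-[(2S,3R)-3-{2-[(2R)-3,3-dimethyloxiran-2-yl]ethyl}-3-methyloxiran-2-yl]-2-(triphenylphosphoranylidene)propanoate | C=CCOC(=O)C(C[C@@H]1O[C@]1(C)CC[C@H]1OC1(C)C)=P(c1ccccc1)(c1ccccc1)c1ccccc1
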